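**Plan**

1. Retrosynthesis: remove the C6 vanillate, the C2 acetate and the 8,9-epoxide oxygen, move the alkene from C8=C9 back to C9=C10, then cut C7–C8 and C1–C5 together.
2. Enabling feature: in the seven-membered ring the oxygenated C6 sits between C5 and C7 and is 1,3 to the tertiary C4–OH of the cyclopentane. That β-hydroxy ketone pattern is an opened α,β-epoxy enol silane, i.e. a 2-silyloxyallyl cation C5–C6–C7, and the other four ring carbons C8–C9–C10–C1 form a diene, so one intramolecular (4+3) cycloaddition closes both rings.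
3. Forward: the C15 chain is built linearly (Wittig dienal, asymmetric propargylation, ynoate, isopropyl cuprate, reduction, Sharpless epoxidation, methyl ketone, enol silane) and folded in step 11 into the trans-fused bicycle.
4. After the cycloaddition: C9=C10 is moved to C8=C9 through the 7,9-dienone and a 1,4-hydrogenation, then C4–OH-directed ketone reduction, C6–OH-directed epoxidation, the two acylations and a final hydrogenolysis.
5. Stereochemistry: C2 from the catalytic asymmetric propargylation; C4 and C5 from the Sharpless epoxide (retention at C4, inversion at C5); C1 from the cycloaddition under control of C2 and the epoxide; C6 by hydride delivery from C4–OH; C8/C9 by oxygen delivery from C6–OH.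

Key step: step 11

Remark: bicyclic compounds are named on the daucane skeleton (cyclopentane C1–C5, cycloheptane C1, C5–C10; methyl on C1 and C8, isopropyl on C4; C1 is the methyl-bearing ring-fusion carbon, C5 the ring-fusion CH). (S)-TRIP is assumed to be the catalyst enantiomer that sends the allenylboronate to the Si face of aldehyde 3.

**Route**

Step 1
Reactants: 1 (E)-but-2-enal; 2 2-(triphenylphosphoranylidene)propanal
Product: 3 (2E,4E)-2-methylhexa-2,4-dienal
Conditions: toluene, 90 °C
Reagents that add atoms: none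
Why: Wittig olefination with a formyl-stabilised ylide, which reacts only at the aldehyde of 1 and should give the (2E)-trisubstituted enal while the existing (E)-alkene is carried over unchanged.

Step 2
Reactants: 3 (2E,4E)-2-methylhexa-2,4-dienal; 4 allenylboronic acid pinacol ester
Product: 5 (4S,5E,7E)-5-methylnona-5,7-dien-1-yn-4-ol
Conditions: (S)-TRIP [(S)-3,3′-bis(2,4,6-triisopropylphenyl)-1,1′-binaphthyl-2,2′-diyl hydrogen phosphate] (5 mol%), 4 Å molecular sieves, toluene, 0 °C; aqueous work-up
Reagents that add atoms: none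
Why: Chiral-phosphoric-acid-catalysed propargylation of an aldehyde with an allenylboronate (SE2′ transfer through a closed six-membered transition state in which the catalyst hydrogen-bonds to a boronate oxygen), expected to add to the Si face of the conjugated aldehyde and so set the carbinol centre (later C2) as S without touching the diene.

Step 3
Reactants: 5 (4S,5E,7E)-5-methylnona-5,7-dien-1-yn-4-ol
Product: 6 tert-butyldimethyl{[(4S,5E,7E)-5-methylnona-5,7-dien-1-yn-4-yl]oxy}silane
Conditions: TBSCl, imidazole, DMF, 23 °C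
Reagents that add atoms: tert-butyldimethylsilyl chloride, CC(C)(C)[Si](C)(C)Cl
Why: Routine silylation of a secondary alcohol, chosen because an ester at this allylic position would not survive the later acetylide, cuprate, hydride and Grignard steps.

Step 4
Reactants: 6 tert-butyldimethyl{[(4S,5E,7E)-5-methylnona-5,7-dien-1-yn-4-yl]oxy}silane
Product: 8 methyl (5S,6E,8E)-5-[(tert-butyldimethylsilyl)oxy]-6-methyldeca-6,8-dien-2-ynoate, via lithium acetylide 7 (not isolated)
Conditions: n-BuLi, THF, −78 °C; then ClCO2Me, −78 → 0 °C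
Reagents that add atoms: methyl chloroformate, COC(=O)Cl
Why: Deprotonation of the terminal alkyne and C-acylation of the lithium acetylide with a chloroformate, a routine entry to 2-ynoates.

Step 5
Reactants: 8 methyl (5S,6E,8E)-5-[(tert-butyldimethylsilyl)oxy]-6-methyldeca-6,8-dien-2-ynoate
Product: 9 methyl (2E,5S,6E,8E)-5-[(tert-butyldimethylsilyl)oxy]-6-methyl-3-(propan-2-yl)deca-2,6,8-trienoate
Conditions: iPrMgCl (2.2 equiv), CuI (1.1 equiv), THF, −78 °C; NH4Cl aq. added at −78 °C
Reagents that add atoms: isopropylmagnesium chloride, CC(C)[Mg]Cl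
Why: Conjugate addition (syn-carbocupration) of an isopropylcuprate to a 2-ynoate at −78 °C followed by protonation of the alkenylcopper with retention should place isopropyl cis to H, that is the chain methylene cis and isopropyl trans to the ester (2E), the geometry that later becomes the C4/C5 relative configuration.

Step 6
Reactants: 9 methyl (2E,5S,6E,8E)-5-[(tert-butyldimethylsilyl)oxy]-6-methyl-3-(propan-2-yl)deca-2,6,8-trienoate
Product: 10 (2E,5S,6E,8E)-5-[(tert-butyldimethylsilyl)oxy]-6-methyl-3-(propan-2-yl)deca-2,6,8-trien-1-ol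
Conditions: iBu2AlH (2.5 equiv), CH2Cl2, −78 °C; aq. KNaC4H4O6 work-up
Reagents that add atoms: none
Why: 1,2-Reduction of the conjugated ester with iBu2AlH to the primary allylic alcohol, which leaves the silyl ether and the diene untouched.

Step 7
Reactants: 10 (2E,5S,6E,8E)-5-[(tert-butyldimethylsilyl)oxy]-6-methyl-3-(propan-2-yl)deca-2,6,8-trien-1-ol
Product: 11 [(2R,3R)-3-{(2S,3E,5E)-2-[(tert-butyldimethylsilyl)oxy]-3-methylhepta-3,5-dien-1-yl}-3-(propan-2-yl)oxiran-2-yl]methanol
Conditions: Ti(OiPr)4 (10 mol%), D-(−)-diethyl tartrate (12 mol%), t-BuOOH, 4 Å molecular sieves, CH2Cl2, −20 °C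
Reagents that add atoms: tert-butyl hydroperoxide, CC(C)(C)OO
Why: Sharpless asymmetric epoxidation, which is reagent-controlled and confined to the allylic-alcohol alkene, so that with D-(−)-tartrate the oxygen should be delivered to the face giving the (2R,3R)-epoxide and fix the future C4 (carbinol oxygen) and C5 centres while the diene is left alone.

Step 8
Reactants: 11 [(2R,3R)-3-{(2S,3E,5E)-2-[(tert-butyldimethylsilyl)oxy]-3-methylhepta-3,5-dien-1-yl}-3-(propan-2-yl)oxiran-2-yl]methanol
Product: 13 1-[(2R,3R)-3-{(2S,3E,5E)-2-[(tert-butyldimethylsilyl)oxy]-3-methylhepta-3,5-dien-1-yl}-3-(propan-2-yl)oxiran-2-yl]ethan-1-ol (both carbinol epimers), via epoxy aldehyde 12 (not isolated)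
Conditions: (COCl)2, DMSO, THF, −78 °C; Et3N; then MeMgBr (excess), −78 °C
Reagents that add atoms: methylmagnesium bromide, C[Mg]Br
Why: Swern oxidation followed in the same flask by Grignard addition, a known telescoped protocol that avoids isolating the labile α,β-epoxy aldehyde 12, the new carbinol centre being of no consequence because it is oxidised in step 9.

Step 9
Reactants: 13 1-[(2R,3R)-3-{(2S,3E,5E)-2-[(tert-butyldimethylsilyl)oxy]-3-methylhepta-3,5-dien-1-yl}-3-(propan-2-yl)oxiran-2-yl]ethan-1-ol
Product: 14 1-[(2S,3R)-3-{(2S,3E,5E)-2-[(tert-butyldimethylsilyl)oxy]-3-methylhepta-3,5-dien-1-yl}-3-(propan-2-yl)oxiran-2-yl]ethan-1-one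
Conditions: Dess–Martin periodinane, NaHCO3, CH2Cl2, 0 → 23 °C
Reagents that add atoms: none
Why: Dess–Martin oxidation of a secondary alcohol under buffered conditions that tolerate the epoxide, the silyl ether and the diene and do not epimerise the epoxide carbon.

Step 10
Reactants: 14 1-[(2S,3R)-3-{(2S,3E,5E)-2-[(tert-butyldimethylsilyl)oxy]-3-methylhepta-3,5-dien-1-yl}-3-(propan-2-yl)oxiran-2-yl]ethan-1-one
Product: 15 triethyl({1-[(2S,3R)-3-{(2S,3E,5E)-2-[(tert-butyldimethylsilyl)oxy]-3-methylhepta-3,5-dien-1-yl}-3-(propan-2-yl)oxiran-2-yl]ethenyl}oxy)silane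
Conditions: LiN(SiMe3)2, Et3SiCl, Et3N, THF, −78 °C
Reagents that add atoms: chlorotriethylsilane, CC[Si](Cl)(CC)CC
Why: Kinetic enolisation at the methyl group, the only readily deprotonated α-position because the other α-carbon is an epoxide carbon, with in situ O-silylation (silyl enol ether formation) to give the 2-silyloxyallyl epoxide.

Step 11
Reactants: 15 triethyl({1-[(2S,3R)-3-{(2S,3E,5E)-2-[(tert-butyldimethylsilyl)oxy]-3-methylhepta-3,5-dien-1-yl}-3-(propan-2-yl)oxiran-2-yl]ethenyl}oxy)silane
Product: 16 (1R,2S,4R,5R,8R)-2-[(tert-butyldimethylsilyl)oxy]-4-[(triethylsilyl)oxy]dauc-9-en-6-one (trans-fused)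
Conditions: Et3SiOTf (0.2 equiv), CH2Cl2, −78 °C; then Et3N
Reagents that add atoms: none
Why: Et3SiOTf silylates the epoxide oxygen, the C5–O bond (aligned with the enol-ether π system) ionises towards a 2-(triethylsilyloxy)allyl cation C5–C6–C7 while the tethered diene attacks C5 from the face opposite the leaving oxygen, the resulting allyl cation C10–C9–C8 collapses onto C7, and loss of the silyl group from the C6 oxonium turns the catalyst over, leaving the C6 ketone and the C4 triethylsilyl ether. The closest known reaction type is the silyl-triflate-catalysed intramolecular (4+3) cycloaddition of α,β-epoxy enol silanes with tethered dienes, a variant of the oxyallyl-cation (4+3) cycloaddition. The cyclopentane closes by C1→C5 attack that is 5-exo with respect to the C1=C10 alkene and endo with respect to the epoxide (tolerated because the C5–O bond is largely ionised), and the cycloheptenone closes by 7-endo union of C7 with C8, suprafacially on the s-cis diene. C4 keeps its Sharpless-derived configuration because its C–O bond is not broken, C5 is set by inversion at the epoxide carbon, C1 is set by the C2 centre (silyloxy group in the alkene plane on the C10–H side, hydrogen next to the C1 methyl) acting together with an extended transition state of the W-shaped cation in which the diene avoids the bulky triethylsilyloxy group, which should give the trans ring fusion, and C8 follows from the (E)-propenyl geometry and is erased in step 12. The step needs periselectivity for the seven-membered ring over five-membered (3+2) closure, proton loss or capture of the cation by the C2 silyl ether oxygen, and it needs the trans fusion; the (E,E)-diene with only H and one methyl as inside substituents can reach the s-cis form, the three-atom tether holds C8 over C7, and the low temperature and non-nucleophilic counter-ion favour ring closure.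

Step 12
Reactants: 16 (1R,2S,4R,5R,8R)-2-[(tert-butyldimethylsilyl)oxy]-4-[(triethylsilyl)oxy]dauc-9-en-6-one
Product: 17 (1R,2S,4R,5R)-2-[(tert-butyldimethylsilyl)oxy]-4-[(triethylsilyl)oxy]dauca-7,9-dien-6-one
Conditions: IBX, 4-methoxypyridine N-oxide, DMSO, 23 °C
Reagents that add atoms: none
Why: IBX dehydrogenation of a ketone to the enone through its enol, in which only the C7–C8 bond can be desaturated because the other α-carbon C5 has no β-hydrogen (C4 and C1 are fully substituted), so the linearly conjugated 7,9-dienone should result and the C8 stereocentre disappears.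

Step 13
Reactants: 17 (1R,2S,4R,5R)-2-[(tert-butyldimethylsilyl)oxy]-4-[(triethylsilyl)oxy]dauca-7,9-dien-6-one
Product: 18 (1R,2S,4R,5R)-2-[(tert-butyldimethylsilyl)oxy]-4-[(triethylsilyl)oxy]dauc-8-en-6-one
Conditions: (η6-C10H8)Cr(CO)3 (naphthalene complex, 20 mol%), H2 (4 atm), THF, 45 °C
Reagents that add atoms: none
Why: Arene-Cr(CO)3-catalysed 1,4-hydrogenation of an s-cis 1,3-diene, which adds hydrogen only to the diene termini C7 and C10 and so should turn the cyclic 2,4-dienone into the β,γ-unsaturated ketone with the C8=C9 alkene, leaving the ketone and the silyl ethers untouched.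

Step 14
Reactants: 18 (1R,2S,4R,5R)-2-[(tert-butyldimethylsilyl)oxy]-4-[(triethylsilyl)oxy]dauc-8-en-6-one
Product: 19 (1R,2S,4R,5R)-2,4-dihydroxydauc-8-en-6-one
Conditions: HF·pyridine, pyridine, THF, 0 → 23 °C
Reagents that add atoms: none
Why: Buffered fluoride cleavage of both silyl ethers under weakly acidic conditions, chosen because basic fluoride could move the β,γ-alkene into conjugation or trigger retro-aldol cleavage of the β-hydroxy ketone.

Step 15
Reactants: 19 (1R,2S,4R,5R)-2,4-dihydroxydauc-8-en-6-one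
Product: 20 (1R,2S,4R,5R)-2-acetoxy-4-hydroxydauc-8-en-6-one
Conditions: Ac2O, pyridine, DMAP (cat.), CH2Cl2, 0 °C
Reagents that add atoms: acetic anhydride, CC(=O)OC(C)=O
Why: Acetylation of the only secondary alcohol, the hindered tertiary C4 alcohol flanked by isopropyl not being expected to react under these mild conditions.

Step 16
Reactants: 20 (1R,2S,4R,5R)-2-acetoxy-4-hydroxydauc-8-en-6-one
Product: 21 (1R,2S,4R,5S,6S)-2-acetoxydauc-8-ene-4,6-diol (2α-acetoxy, 4β-OH, 6α-OH)
Conditions: Me4NBH(OAc)3, MeCN/AcOH (1:1), −30 → 0 °C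
Reagents that add atoms: none
Why: Evans–Saksena hydroxyl-directed reduction, in which the C4 hydroxyl (cis to C6 on the cyclopentane) exchanges onto boron and delivers hydride to the β-face of the C6 ketone, which should give the 6α-alcohol (4,6-anti diol, C6 = S) that an external hydride attacking the less hindered α-face would not give.

Step 17
Reactants: 21 (1R,2S,4R,5S,6S)-2-acetoxydauc-8-ene-4,6-diol
Product: 22 (1R,2S,4R,5S,6S,8R,9S)-2-acetoxy-8,9-epoxydaucane-4,6-diol
Conditions: VO(acac)2 (5 mol%), t-BuOOH, CH2Cl2, 0 → 23 °C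
Reagents that add atoms: tert-butyl hydroperoxide, CC(C)(C)OO
Why: VO(acac)2-catalysed epoxidation directed by the homoallylic C6 hydroxyl, which should deliver oxygen to the C8=C9 alkene syn to that hydroxyl (α-face) and set C8 (R) and C9 (S), the tertiary C4 hydroxyl being too remote to direct.

Step 18
Reactants: 22 (1R,2S,4R,5S,6S,8R,9S)-2-acetoxy-8,9-epoxydaucane-4,6-diol; 23 4-(benzyloxy)-3-methoxybenzoic acid
Product: 25 (1R,2S,4R,5S,6S,8R,9S)-2-acetoxy-8,9-epoxy-4-hydroxydaucan-6-yl 4-(benzyloxy)-3-methoxybenzoate, via mixed anhydride 24 (not isolated)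
Conditions: 23, 2,4,6-trichlorobenzoyl chloride, Et3N, THF, 23 °C; then 22, DMAP, toluene, 50 °C
Reagents that add atoms: none
Why: Yamaguchi esterification through the mixed anhydride 24, suited to the hindered secondary C6 alcohol, in which the tertiary C4 alcohol is not acylated and the amine-buffered medium spares the epoxide.

Step 19
Reactants: 25 (1R,2S,4R,5S,6S,8R,9S)-2-acetoxy-8,9-epoxy-4-hydroxydaucan-6-yl 4-(benzyloxy)-3-methoxybenzoate
Product: 26 (1R,2S,4R,5S,6S,8R,9S)-2-acetoxy-8,9-epoxy-4-hydroxydaucan-6-yl 4-hydroxy-3-methoxybenzoate (target, CNP0241679.3)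
Conditions: H2 (1 atm), Pd/C (10% palladium on carbon), EtOAc, 23 °C
Reagents that add atoms: none
Why: Hydrogenolysis of the benzyl aryl ether over Pd/C under neutral conditions, which should free the phenol without affecting the two esters or the non-benzylic trisubstituted epoxide, no alkene being left in the molecule.

**Compound list**

1 | (E)-but-2-enal (crotonaldehyde) | C/C=C/C=O | starting material
2 | 2-(triphenylphosphoranylidene)propanal | CC(C=O)=P(c1ccccc1)(c1ccccc1)c1ccccc1 | starting material
3 | (2E,4E)-2-methylhexa-2,4-dienal | O=C/C(C)=C/C=C/C | intermediate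
4 | allenylboronic acid pinacol ester | C=C=CB1OC(C)(C)C(C)(C)O1 | starting material
5 | (4S,5E,7E)-5-methylnona-5,7-dien-1-yn-4-ol | C#CC[C@H](O)/C(C)=C/C=C/C | intermediate
6 | tert-butyldimethyl{[(4S,5E,7E)-5-methylnona-5,7-dien-1-yn-4-yl]oxy}silane | C#CC[C@H](O[Si](C)(C)C(C)(C)C)/C(C)=C/C=C/C | intermediate
7 | lithium acetylide of 6 (not isolated) | [Li]C#CC[C@H](O[Si](C)(C)C(C)(C)C)/C(C)=C/C=C/C | intermediate
8 | methyl (5S,6E,8E)-5-[(tert-butyldimethylsilyl)oxy]-6-methyldeca-6,8-dien-2-ynoate | COC(=O)C#CC[C@H](O[Si](C)(C)C(C)(C)C)/C(C)=C/C=C/C | intermediate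
9 | methyl (2E,5S,6E,8E)-5-[(tert-butyldimethylsilyl)oxy]-6-methyl-3-(propan-2-yl)deca-2,6,8-trienoate | COC(=O)/C=C(/C(C)C)C[C@H](O[Si](C)(C)C(C)(C)C)/C(C)=C/C=C/C | intermediate
10 | (2E,5S,6E,8E)-5-[(tert-butyldimethylsilyl)oxy]-6-methyl-3-(propan-2-yl)deca-2,6,8-trien-1-ol | OC/C=C(/C(C)C)C[C@H](O[Si](C)(C)C(C)(C)C)/C(C)=C/C=C/C | intermediate
11 | [(2R,3R)-3-{(2S,3E,5E)-2-[(tert-butyldimethylsilyl)oxy]-3-methylhepta-3,5-dien-1-yl}-3-(propan-2-yl)oxiran-2-yl]methanol | OC[C@H]1O[C@@]1(C(C)C)C[C@H](O[Si](C)(C)C(C)(C)C)/C(C)=C/C=C/C | intermediate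
12 | (2S,3R)-3-{(2S,3E,5E)-2-[(tert-butyldimethylsilyl)oxy]-3-methylhepta-3,5-dien-1-yl}-3-(propan-2-yl)oxirane-2-carbaldehyde (not isolated) | O=C[C@H]1O[C@@]1(C(C)C)C[C@H](O[Si](C)(C)C(C)(C)C)/C(C)=C/C=C/C | intermediate
13 | 1-[(2R,3R)-3-{(2S,3E,5E)-2-[(tert-butyldimethylsilyl)oxy]-3-methylhepta-3,5-dien-1-yl}-3-(propan-2-yl)oxiran-2-yl]ethan-1-ol (both carbinol epimers) | CC(O)[C@H]1O[C@@]1(C(C)C)C[C@H](O[Si](C)(C)C(C)(C)C)/C(C)=C/C=C/C | intermediate
14 | 1-[(2S,3R)-3-{(2S,3E,5E)-2-[(tert-butyldimethylsilyl)oxy]-3-methylhepta-3,5-dien-1-yl}-3-(propan-2-yl)oxiran-2-yl]ethan-1-one | CC(=O)[C@H]1O[C@@]1(C(C)C)C[C@H](O[Si](C)(C)C(C)(C)C)/C(C)=C/C=C/C | intermediate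
15 | triethyl({1-[(2S,3R)-3-{(2S,3E,5E)-2-[(tert-butyldimethylsilyl)oxy]-3-methylhepta-3,5-dien-1-yl}-3-(propan-2-yl)oxiran-2-yl]ethenyl}oxy)silane | C=C(O[Si](CC)(CC)CC)[C@H]1O[C@@]1(C(C)C)C[C@H](O[Si](C)(C)C(C)(C)C)/C(C)=C/C=C/C | intermediate
16 | (1R,2S,4R,5R,8R)-2-[(tert-butyldimethylsilyl)oxy]-4-[(triethylsilyl)oxy]dauc-9-en-6-one | O=C2C[C@@H](C)C=C[C@@]3(C)[C@@H](O[Si](C)(C)C(C)(C)C)C[C@@](O[Si](CC)(CC)CC)(C(C)C)[C@H]23 | intermediate
17 | (1R,2S,4R,5R)-2-[(tert-butyldimethylsilyl)oxy]-4-[(triethylsilyl)oxy]dauca-7,9-dien-6-one | O=C2C=C(C)C=C[C@@]3(C)[C@@H](O[Si](C)(C)C(C)(C)C)C[C@@](O[Si](CC)(CC)CC)(C(C)C)[C@H]23 | intermediate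
18 | (1R,2S,4R,5R)-2-[(tert-butyldimethylsilyl)oxy]-4-[(triethylsilyl)oxy]dauc-8-en-6-one | O=C2CC(C)=CC[C@@]3(C)[C@@H](O[Si](C)(C)C(C)(C)C)C[C@@](O[Si](CC)(CC)CC)(C(C)C)[C@H]23 | intermediate
19 | (1R,2S,4R,5R)-2,4-dihydroxydauc-8-en-6-one | O=C2CC(C)=CC[C@@]3(C)[C@@H](O)C[C@@](O)(C(C)C)[C@H]23 | intermediate
20 | (1R,2S,4R,5R)-2-acetoxy-4-hydroxydauc-8-en-6-one | O=C2CC(C)=CC[C@@]3(C)[C@@H](OC(C)=O)C[C@@](O)(C(C)C)[C@H]23 | intermediate
21 | (1R,2S,4R,5S,6S)-2-acetoxydauc-8-ene-4,6-diol | O[C@H]2CC(C)=CC[C@@]3(C)[C@@H](OC(C)=O)C[C@@](O)(C(C)C)[C@H]23 | intermediate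
22 | (1R,2S,4R,5S,6S,8R,9S)-2-acetoxy-8,9-epoxydaucane-4,6-diol | O[C@H]2C[C@@]3(C)O[C@H]3C[C@@]3(C)[C@@H](OC(C)=O)C[C@@](O)(C(C)C)[C@H]23 | intermediate
23 | 4-(benzyloxy)-3-methoxybenzoic acid | COc1cc(C(=O)O)ccc1OCc1ccccc1 | starting material
24 | 4-(benzyloxy)-3-methoxybenzoic 2,4,6-trichlorobenzoic anhydride (not isolated) | COc1cc(C(=O)OC(=O)c2c(Cl)cc(Cl)cc2Cl)ccc1OCc1ccccc1 | intermediate
25 | (1R,2S,4R,5S,6S,8R,9S)-2-acetoxy-8,9-epoxy-4-hydroxydaucan-6-yl 4-(benzyloxy)-3-methoxybenzoate | COc1cc(C(=O)O[C@H]2C[C@@]3(C)O[C@H]3C[C@@]3(C)[C@@H](OC(C)=O)C[C@@](O)(C(C)C)[C@H]23)ccc1OCc1ccccc1 | intermediate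
26 | (1R,2S,4R,5S,6S,8R,9S)-2-acetoxy-8,9-epoxy-4-hydroxydaucan-6-yl 4-hydroxy-3-methoxybenzoate | COc1cc(C(=O)O[C@H]2C[C@@]3(C)O[C@H]3C[C@@]3(C)[C@@H](OC(C)=O)C[C@@](O)(C(C)C)[C@H]23)ccc1O | target

**Step count and risks**

Total steps: 19. Longest linear sequence: 19 steps (1 → 26).

Steps most likely to fail:

Step 11. The cascade may stall after the first C–C bond (proton loss from the allyl cation, five-membered (3+2) closure, or capture of the C5 cation by the C2 silyl ether oxygen), or it may close with the cis ring fusion. The fallback sets out from 14 and generates a free oxyallyl cation by base instead of by epoxide ionisation. Reduction of the epoxy ketone with SmI2 in THF/MeOH at −78 °C should cleave the Cα–O bond and give (4S,6S,7E,9E)-6-[(tert-butyldimethylsilyl)oxy]-4-hydroxy-7-methyl-4-(propan-2-yl)undeca-7,9-dien-2-one F1. Silylation of the tertiary alcohol with Et3SiOTf and 2,6-lutidine gives the triethylsilyl ether F2. Kinetic enolisation at the methyl group (LiN(SiMe3)2, Me3SiCl, −78 °C) and chlorination of the silyl enol ether with N-chlorosuccinimide gives the 1-chloro ketone F3. Treating F3 with Et3N in CF3CH2OH at 23 °C should enolise towards C5 and ionise the C7–Cl bond to the 2-oxyallyl cation, whose intramolecular (4+3) cycloaddition with the diene gives 16, where the route is rejoined. In this variant C5 rests on substrate control by the C4 silyloxy centre and not on epoxide inversion.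

Step 13. The hindered diene may fail to bind chromium, the ketone may be over-reduced, or the new C8=C9 alkene may drift into conjugation. The fallback sets out from 17 and replaces catalytic hydrogenation by an electron-transfer reduction whose regiochemistry is fixed by kinetic protonation. Li metal (2.2 equiv) in liquid NH3/THF with one equivalent of t-BuOH at −78 °C should reduce the dienone, with protonation at C10, to the lithium 6,8-dienolate F4 (not isolated). Inverse quench into NH4Cl then protonates at C7 to give 18, where the route is rejoined.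

Step 17. Oxygen may be delivered to the β-face, or the 4,6-diol may bind vanadium unproductively so that the reaction is slow and unselective. The fallback sets out from 21 and exchanges the order of acylation and epoxidation, so that selectivity rests on steric shielding and not on hydroxyl delivery. Yamaguchi esterification of 21 with 23 (through 24, as in step 18) gives (1R,2S,4R,5S,6S)-2-acetoxy-4-hydroxydauc-8-en-6-yl 4-(benzyloxy)-3-methoxybenzoate F5. Epoxidation of F5 with m-chloroperbenzoic acid and NaHCO3 in CH2Cl2 at 0 °C, where the β-face of C8=C9 is screened by the angular C1 methyl so that attack from the α-face is expected, gives 25, where the route is rejoined.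

**Further compounds**

F1 | step 11 | (4S,6S,7E,9E)-6-[(tert-butyldimethylsilyl)oxy]-4-hydroxy-7-methyl-4-(propan-2-yl)undeca-7,9-dien-2-one | CC(=O)C[C@](O)(C(C)C)C[C@H](O[Si](C)(C)C(C)(C)C)/C(C)=C/C=C/C
F2 | step 11 | (4S,6S,7E,9E)-6-[(tert-butyldimethylsilyl)oxy]-7-methyl-4-(propan-2-yl)-4-[(triethylsilyl)oxy]undeca-7,9-dien-2-one | CC(=O)C[C@](O[Si](CC)(CC)CC)(C(C)C)C[C@H](O[Si](C)(C)C(C)(C)C)/C(C)=C/C=C/C
F3 | step 11 | (4S,6S,7E,9E)-6-[(tert-butyldimethylsilyl)oxy]-1-chloro-7-methyl-4-(propan-2-yl)-4-[(triethylsilyl)oxy]undeca-7,9-dien-2-one | ClCC(=O)C[C@](O[Si](CC)(CC)CC)(C(C)C)C[C@H](O[Si](C)(C)C(C)(C)C)/C(C)=C/C=C/C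
F4 | step 13 | lithium 6,8-dienolate of 18 (lithium 2-[(tert-butyldimethylsilyl)oxy]-4-[(triethylsilyl)oxy]dauca-6,8-dien-6-olate) | [Li]OC2=CC(C)=CC[C@@]3(C)[C@@H](O[Si](C)(C)C(C)(C)C)C[C@@](O[Si](CC)(CC)CC)(C(C)C)[C@H]23
F5 | step 17 | (1R,2S,4R,5S,6S)-2-acetoxy-4-hydroxydauc-8-en-6-yl 4-(benzyloxy)-3-methoxybenzoate | COc1cc(C(=O)O[C@H]2CC(C)=CC[C@@]3(C)[C@@H](OC(C)=O)C[C@@](O)(C(C)C)[C@H]23)ccc1OCc1ccccc1
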